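**Retrosynthetic overview**
- The target has one carbocycle, a cyclohexene: C1 (H, isopropenyl), C2 (H2), C3 (H)=C4 (CH3), C5 (H, CH2OAr), C6 (CH3, CH2CH2CO2H). The plan reads quaternary C6 as the α-carbon of a 2-methyl aldehyde whose CHO carbon becomes C5, and C1 as the carbon β to a ketone placed at C3.
- Late disconnections: the acid comes from its tert-butyl ester, and the aryl ether from a Mitsunobu coupling of C5–CH2OH with umbelliferone, whose bicycle is bought intact. C5–CH2OH and the C3=C4 alkene come from a suprafacial Still–Wittig shift of the C3 allylic alcohol, and the isopropenyl group from the C1 methyl ester via the methyl ketone.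
- The only ring made is closed in one flask. C6–C1 forms by enamine Michael addition and C4=C5 by aldol condensation, from racemic aldehyde 4 and keto enoate 10.
- Aldehyde 4 comes from propanal and tert-butyl acrylate (Stork enamine). Enoate 10 comes from methyl glyoxylate and the 2-oxobutyl ylide (Wittig).

Key step: step 4

Remark: the ring numbering C1–C6 above is kept for every compound, and "upper face" means the face that carries the C6 methyl group.
Assumption: the (1R,2R) antipode of the catalyst is written in step 4 by analogy with related enamine additions. The sense of induction is to be confirmed in a pilot run, and the equally available (1S,2S) antipode is used if ent-12 forms.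

**Step 1**
Reactants: 1 propanal; 2 tert-butyl acrylate
Product: 4 rac-tert-butyl 4-methyl-5-oxopentanoate, via piperidine enamine 3 (not isolated)
Conditions: piperidine, K2CO3, Et2O, 0 °C → rt, filter, concentrate; 2, MeCN, reflux; AcOH–NaOAc–H2O, 40 °C
Reagents that add atoms: water, O
Why: In this Stork enamine Michael addition the aldehyde enamine adds once to the acrylate, the more hindered product enamine does not add again, and buffered hydrolysis returns the aldehyde without harming the tert-butyl ester; the new α-centre is racemic, which does not matter because step 4 erases it.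

**Step 2**
Reactants: 5 1-bromobutan-2-one; 6 triphenylphosphine
Product: 8 1-(triphenyl-λ5-phosphanylidene)butan-2-one, via phosphonium bromide 7 (not isolated)
Conditions: toluene, rt → 60 °C; then 2 M NaOH, CH2Cl2/H2O, rt
Reagents that add atoms: none
Why: SN2 quaternisation of the phosphine by the primary α-bromo ketone and deprotonation of the acidic P–CH2–C=O position is the standard preparation of a ketone-stabilised Wittig ylide.

**Step 3**
Reactants: 8 1-(triphenyl-λ5-phosphanylidene)butan-2-one; 9 methyl glyoxylate
Product: 10 methyl (E)-4-oxohex-2-enoate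
Conditions: freshly distilled 9, CH2Cl2, 0 °C → rt
Reagents that add atoms: none
Why: Wittig olefination of a reactive aldehyde with a stabilised ylide under neutral, salt-free conditions should be E-selective and spares the base-sensitive keto enoate.

**Step 4**
Reactants: 4 rac-tert-butyl 4-methyl-5-oxopentanoate; 10 methyl (E)-4-oxohex-2-enoate
Product: 12 methyl (1S,2S)-2-(3-tert-butoxy-3-oxopropyl)-2,4-dimethyl-5-oxocyclohex-3-ene-1-carboxylate (route numbering 1S,6S; CO2Me cis to the C6 methyl), via keto aldehyde 11 (not isolated)
Conditions: 4 (2 equiv), 1-[(1R,2R)-2-aminocyclohexyl]-3-[3,5-bis(trifluoromethyl)phenyl]thiourea (20 mol %), PhCO2H (20 mol %), H2O (2 equiv), toluene (2 M), rt → 40 °C; once 10 is consumed, pyrrolidine/AcOH (30 mol % each), 50 °C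
Reagents that add atoms: none
Why: Either enantiomer of 4 condenses with the primary amine to the same trisubstituted enamine, so the α-stereocentre is erased and the racemate converges; the enamine carbon (future C6) adds to C2 of 10 while the thiourea N–H bonds hold the ketone oxygen, hydrolysis frees keto aldehyde 11, and in the second stage the pyrrolidine enamine on the ethyl side of the ketone attacks the non-enolisable aldehyde and water is lost. The closest known reactions are primary-amine-catalysed Michael additions of α-branched aldehydes to nitroalkenes, maleimides and vinyl ketones, amine-catalysed additions of linear aldehydes to γ-keto enoates at the carbon α to the ester, and the Robinson-type cyclodehydration of 1,5-keto aldehydes. The ring closes by a 6-(enolendo)-exo-trig aldol addition (C4 onto C5) followed by E1cB dehydration, and it is the only closure open to 11 because every other enolisable site would give a three- or four-membered ring. C6 is controlled by the catalyst, which should expose only the Si face of the E enamine (CH3 cis to N), and C1 by an open synclinal transition state in which the Re face of C2 of 10 is attacked with the ketone-bearing alkene carbon under the nitrogen and CO2Me anti to the enamine C=C; this arrangement maps directly onto the chair with CO2Me and the propanoate chain equatorial and the C6 methyl axial, that is CO2Me cis to CH3. The step needs regioselectivity (attack β to the ketone, not β to the ester), secured by the stronger acceptor character of the ketone and its hydrogen bonding to the thiourea, and it needs a high E:Z enamine ratio, which a methyl versus primary-alkyl pair secures only in part, so the C6 epimer is the expected minor product and is to be removed by chromatography of 12. C1 is α only to the ester and is not enolised by the amine salts of either stage, so the configuration set in the addition should persist.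

**Step 5**
Reactants: 12 enone diester
Product: 13 methyl (1S,2S,5R)-2-(3-tert-butoxy-3-oxopropyl)-5-hydroxy-2,4-dimethylcyclohex-3-ene-1-carboxylate (route numbering 1S,3R,6S; 3-OH on the upper face, cis to CO2Me)
Conditions: NaBH4, CeCl3·7H2O, MeOH, −78 → −40 °C; pH 7 buffer
Reagents that add atoms: none
Why: In this Luche 1,2-reduction, by analogy with carvone → cis-carveol, hydride should enter axially from the lower face of the conformer with CO2Me and chain equatorial, giving the pseudo-equatorial 3R alcohol; both esters are inert, and the cold neutral quench suppresses lactonisation onto the cis ester.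

**Step 6**
Reactants: 13 allylic alcohol
Product: 14 methyl (1S,2S,5R)-2-(3-tert-butoxy-3-oxopropyl)-5-[(tert-butyldimethylsilyl)oxy]-2,4-dimethylcyclohex-3-ene-1-carboxylate
Conditions: TBSCl, imidazole, DMF, rt
Reagents that add atoms: tert-butyldimethylsilyl chloride, CC(C)(C)[Si](C)(C)Cl
Why: Imidazole-promoted silylation protects the alcohol without generating a free alkoxide, which would attack the cis C1 ester, and it leaves all three stereocentres untouched.

**Step 7**
Reactants: 14 silyl ether diester
Product: 15 tert-butyl 3-[(1S,4R,6S)-4-[(tert-butyldimethylsilyl)oxy]-6-[methoxy(methyl)carbamoyl]-1,3-dimethylcyclohex-2-en-1-yl]propanoate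
Conditions: MeNH(OMe)·HCl, i-PrMgCl, THF, −20 → 0 °C; aq. NH4Cl
Reagents that add atoms: N,O-dimethylhydroxylamine hydrochloride, CNOC.Cl
Why: In this Weinreb amide synthesis by direct ester aminolysis the small magnesium amide attacks the methyl ester, while the tert-butyl ester is shielded by its alkoxy group, and the low temperature should avoid enolisation at C1.

**Step 8**
Reactants: 15 Weinreb amide
Product: 16 tert-butyl 3-[(1S,4R,6S)-6-acetyl-4-[(tert-butyldimethylsilyl)oxy]-1,3-dimethylcyclohex-2-en-1-yl]propanoate
Conditions: MeMgBr, THF, −20 → 0 °C; cold aq. NH4Cl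
Reagents that add atoms: methylmagnesium bromide, C[Mg]Br
Why: In the Weinreb ketone synthesis the chelated tetrahedral adduct stops the addition at one methyl group, tert-butyl esters survive MeMgBr at or below 0 °C, and the cold buffered quench protects the now epimerisable C1.

**Step 9**
Reactants: 16 methyl ketone
Product: 17 tert-butyl 3-[(1S,4R,6R)-4-[(tert-butyldimethylsilyl)oxy]-1,3-dimethyl-6-(prop-1-en-2-yl)cyclohex-2-en-1-yl]propanoate
Conditions: Tebbe reagent (1.2 equiv), pyridine (cat.), THF–toluene, −40 → 0 °C; aq. NaOH
Reagents that add atoms: Tebbe reagent, [CH2-2].[Cl-].C[Al+]C.[Ti+4].[cH-]1cccc1.[cH-]1cccc1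
Why: In the Tebbe methylenation the non-basic titanium methylidene reacts by [2+2] addition and cycloreversion, takes hindered ketones faster than esters, and does not enolise the ketone, so C1 keeps its configuration (the descriptor changes to R only through CIP priorities).

**Step 10**
Reactants: 17 silyl ether
Product: 18 tert-butyl 3-[(1S,4R,6R)-4-hydroxy-1,3-dimethyl-6-(prop-1-en-2-yl)cyclohex-2-en-1-yl]propanoate
Conditions: TBAF, THF, rt
Reagents that add atoms: none
Why: Fluoride desilylation is safe here because no epimerisable centre remains and the tert-butyl ester tolerates TBAF.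

**Step 11**
Reactants: 18 allylic alcohol
Product: 19 tert-butyl 3-[(1S,4R,6R)-1,3-dimethyl-6-(prop-1-en-2-yl)-4-[(tributylstannyl)methoxy]cyclohex-2-en-1-yl]propanoate
Conditions: KH (1.2 equiv), THF, 0 °C; Bu3SnCH2I, 0 °C → rt
Reagents that add atoms: tributyl(iodomethyl)stannane, CCCC[Sn](CCCC)(CCCC)CI
Why: Williamson etherification of the potassium alkoxide with the reactive iodomethylstannane leaves the C3–O bond and its configuration intact, and the ester chain on the opposite face is out of reach of the alkoxide.

**Step 12**
Reactants: 19 stannylmethyl ether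
Product: 22 tert-butyl 3-[(1R,2R,6R)-2-(hydroxymethyl)-1,3-dimethyl-6-(prop-1-en-2-yl)cyclohex-3-en-1-yl]propanoate (route numbering 1R,5R,6R), via lithium enolate 20 (not isolated), via lithiomethyl ether 21 (not isolated)
Conditions: LDA (1.1 equiv), THF, −78 °C; n-BuLi (2.4 equiv), −78 → −30 °C; aq. NH4Cl
Reagents that add atoms: none
Why: In this Still–Wittig [2,3] rearrangement LDA first masks the ester as its lithium enolate (no stereocentre at that carbon; it is restored on quench), the excess n-BuLi consumes the liberated amine and effects tin–lithium exchange, and the α-alkoxy carbanion migrates suprafacially from the upper-face C3–O to the upper face of C5, setting C5 (R) cis to the C6 methyl and the isopropenyl group and moving the alkene to C3=C4.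

**Step 13**
Reactants: 22 homoallylic primary alcohol; 23 umbelliferone (7-hydroxycoumarin)
Product: 24 tert-butyl 3-[(1R,2R,6R)-1,3-dimethyl-2-{[(2-oxo-2H-chromen-7-yl)oxy]methyl}-6-(prop-1-en-2-yl)cyclohex-3-en-1-yl]propanoate
Conditions: PPh3, DIAD, THF, 0 °C → rt
Reagents that add atoms: none
Why: In this Mitsunobu etherification the acidic 7-hydroxyl of the coumarin displaces the activated primary, non-stereogenic carbinol under neutral conditions that leave the lactone, the ester and both alkenes alone.

**Step 14**
Reactants: 24 aryl ether tert-butyl ester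
Product: 26 3-[(1R,2R,6R)-1,3-dimethyl-2-{[(2-oxo-2H-chromen-7-yl)oxy]methyl}-6-(prop-1-en-2-yl)cyclohex-3-en-1-yl]propanoic acid (target), via trimethylsilyl ester 25 (not isolated)
Conditions: TMSOTf, 2,6-lutidine, CH2Cl2, 0 °C → rt; then pH 4 citrate buffer
Reagents that add atoms: none
Why: In this silyl-triflate cleavage of the tert-butyl ester, carbonyl silylation expels the tert-butyl cation, which is taken off as isobutene by lutidine, so no free Brønsted acid can protonate the isopropenyl or ring alkene and no base opens the coumarin; the silyl ester hydrolyses on work-up.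

**Compound list**
1 | propanal | CCC=O | starting material
2 | tert-butyl acrylate | C=CC(=O)OC(C)(C)C | starting material
3 | (E)-1-(prop-1-en-1-yl)piperidine | C/C=C/N1CCCCC1 | intermediate
4 | rac-tert-butyl 4-methyl-5-oxopentanoate | CC(C=O)CCC(=O)OC(C)(C)C | intermediate
5 | 1-bromobutan-2-one | CCC(=O)CBr | starting material
6 | triphenylphosphine | c1ccc(cc1)P(c1ccccc1)c1ccccc1 | starting material
7 | (2-oxobutyl)triphenylphosphonium bromide | CCC(=O)C[P+](c1ccccc1)(c1ccccc1)c1ccccc1.[Br-] | intermediate
8 | 1-(triphenyl-λ5-phosphanylidene)butan-2-one | CCC(=O)C=P(c1ccccc1)(c1ccccc1)c1ccccc1 | intermediate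
9 | methyl glyoxylate | O=CC(=O)OC | starting material
10 | methyl (E)-4-oxohex-2-enoate | CCC(=O)/C=C/C(=O)OC | intermediate
11 | methyl (2S)-2-[(2R)-5-tert-butoxy-2-methyl-1,5-dioxopentan-2-yl]-4-oxohexanoate | COC(=O)[C@@H](CC(=O)CC)[C@](C)(C=O)CCC(=O)OC(C)(C)C | intermediate
12 | methyl (1S,2S)-2-(3-tert-butoxy-3-oxopropyl)-2,4-dimethyl-5-oxocyclohex-3-ene-1-carboxylate | COC(=O)[C@H]1CC(=O)C(C)=C[C@]1(C)CCC(=O)OC(C)(C)C | intermediate
13 | methyl (1S,2S,5R)-2-(3-tert-butoxy-3-oxopropyl)-5-hydroxy-2,4-dimethylcyclohex-3-ene-1-carboxylate | COC(=O)[C@H]1C[C@@H](O)C(C)=C[C@]1(C)CCC(=O)OC(C)(C)C | intermediate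
14 | TBS ether of 13 | COC(=O)[C@H]1C[C@@H](O[Si](C)(C)C(C)(C)C)C(C)=C[C@]1(C)CCC(=O)OC(C)(C)C | intermediate
15 | C1 Weinreb amide (1S,4R,6S) | CON(C)C(=O)[C@H]1C[C@@H](O[Si](C)(C)C(C)(C)C)C(C)=C[C@]1(C)CCC(=O)OC(C)(C)C | intermediate
16 | C1 methyl ketone (1S,4R,6S) | CC(=O)[C@H]1C[C@@H](O[Si](C)(C)C(C)(C)C)C(C)=C[C@]1(C)CCC(=O)OC(C)(C)C | intermediate
17 | C1 isopropenyl TBS ether (1S,4R,6R) | C=C(C)[C@H]1C[C@@H](O[Si](C)(C)C(C)(C)C)C(C)=C[C@]1(C)CCC(=O)OC(C)(C)C | intermediate
18 | C3 allylic alcohol (1S,4R,6R) | C=C(C)[C@H]1C[C@@H](O)C(C)=C[C@]1(C)CCC(=O)OC(C)(C)C | intermediate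
19 | C3 (tributylstannyl)methyl ether | C=C(C)[C@H]1C[C@@H](OC[Sn](CCCC)(CCCC)CCCC)C(C)=C[C@]1(C)CCC(=O)OC(C)(C)C | intermediate
20 | lithium ester enolate of 19 | C=C(C)[C@H]1C[C@@H](OC[Sn](CCCC)(CCCC)CCCC)C(C)=C[C@]1(C)CC=C([O-])OC(C)(C)C.[Li+] | intermediate
21 | C3 lithiomethyl ether, ester enolate | C=C(C)[C@H]1C[C@@H](OC[Li])C(C)=C[C@]1(C)CC=C([O-])OC(C)(C)C.[Li+] | intermediate
22 | tert-butyl 3-[(1R,2R,6R)-2-(hydroxymethyl)-1,3-dimethyl-6-(prop-1-en-2-yl)cyclohex-3-en-1-yl]propanoate | C=C(C)[C@H]1CC=C(C)[C@@H](CO)[C@]1(C)CCC(=O)OC(C)(C)C | intermediate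
23 | umbelliferone | O=c1ccc2ccc(O)cc2o1 | starting material
24 | umbelliferyl ether tert-butyl ester | C=C(C)[C@H]1CC=C(C)[C@@H](COc2ccc3ccc(=O)oc3c2)[C@]1(C)CCC(=O)OC(C)(C)C | intermediate
25 | umbelliferyl ether trimethylsilyl ester | C=C(C)[C@H]1CC=C(C)[C@@H](COc2ccc3ccc(=O)oc3c2)[C@]1(C)CCC(=O)O[Si](C)(C)C | intermediate
26 | CNP0103683.1, 3-[(1R,2R,6R)-1,3-dimethyl-2-{[(2-oxo-2H-chromen-7-yl)oxy]methyl}-6-(prop-1-en-2-yl)cyclohex-3-en-1-yl]propanoic acid | C=C(C)[C@H]1CC=C(C)[C@@H](COc2ccc3ccc(=O)oc3c2)[C@]1(C)CCC(=O)O | target

**Step count**
Total: 14 steps. Longest linear sequence: 13 steps (5 → 8 → 10 → 12 → … → 26, steps 2–14).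

**Steps most likely to fail**

Step 4.
- Bond formation between a fully substituted enamine carbon and a β-substituted acceptor may be slow.
- Reaction through the Z enamine may erode the diastereomer ratio.
- The catalyst may be lost by conjugate addition to 10 or by lactam formation with the γ-keto ester unit.

The fallback sets out from 4 and returns at 11. It replaces catalysis by a stoichiometric chiral auxiliary.
- Aldehyde 4 is condensed with (S)-1-phenylethylamine (molecular sieves, toluene) to the aldimine F1, whose α-epimers interconvert through the secondary enamine tautomer.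
- F1 is stirred with 10 neat or in THF (rt → 50 °C). The enamine tautomer adds through a compact cyclic transition state with internal N–H transfer (chiral-imine Michael reaction) to give the adduct imine F2.
- Aqueous acetic acid hydrolyses F2 to 11, which is closed to 12 with pyrrolidinium acetate as in the second stage of step 4.
- The antipode of the amine is chosen after a pilot run.

Step 12.
- The ether oxygen is pseudo-equatorial in the resting half-chair. The conformer that aligns C3–O with the π system places the isopropenyl group axial on the same face, so the [2,3] shift may be slow.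
- A [1,2] shift, protonation of the carbanion by residual diisopropylamine, or attack of organolithium on incompletely masked ester may then take over.

The fallback sets out from 18 and returns at 22. It avoids organolithium reagents altogether.
- Alcohol 18 is heated with N,N-dimethylformamide dimethyl acetal in refluxing xylene with removal of methanol. Acetal exchange gives the mixed acetal F3.
- F3 loses methanol and undergoes the suprafacial carbene-type [2,3] shift (Büchi rearrangement) to the β,γ-unsaturated dimethylamide F4.
- The Schwartz reagent (Cp2Zr(H)Cl, THF, rt, esters tolerated) takes F4 to the aldehyde F5.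
- F5 is reduced at once with NaBH4 in MeOH at 0 °C to 22.

Step 7.
- Shielding of the C1 ester by the neighbouring quaternary carbon may leave the aminolysis incomplete.
- Forcing the reaction may bring attack on the tert-butyl ester or enolisation at C1.

The fallback sets out from 13 and returns at 15. It uses the cis C3 hydroxyl to activate the C1 carboxyl.
- Alcohol 13 is lactonised (DBU, toluene, 80 °C, 4 Å sieves) to the bridged allylic lactone F6, which has a 6-oxabicyclo[3.2.1]oct-3-en-7-one core.
- The strained lactone is far more electrophilic than the tert-butyl ester and is opened with the aluminium amide from Me3Al and MeNH(OMe)·HCl (CH2Cl2, 0 °C → rt) to the hydroxy Weinreb amide F7.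
- F7 is silylated immediately (TBSCl, imidazole, DMF) to 15.

**Further compounds**
F1 | step 4 | tert-butyl 4-methyl-5-{[(1S)-1-phenylethyl]imino}pentanoate | CC(/C=N/[C@@H](C)c1ccccc1)CCC(=O)OC(C)(C)C
F2 | step 4 | (1S)-1-phenylethyl aldimine of 11 | COC(=O)[C@@H](CC(=O)CC)[C@](C)(/C=N/[C@@H](C)c1ccccc1)CCC(=O)OC(C)(C)C
F3 | step 12 | C3 O-[(dimethylamino)(methoxy)methyl] mixed acetal of 18 | C=C(C)[C@H]1C[C@@H](OC(OC)N(C)C)C(C)=C[C@]1(C)CCC(=O)OC(C)(C)C
F4 | step 12 | C5 N,N-dimethylcarboxamide, alkene at C3=C4 | C=C(C)[C@H]1CC=C(C)[C@@H](C(=O)N(C)C)[C@]1(C)CCC(=O)OC(C)(C)C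
F5 | step 12 | C5 carbaldehyde, alkene at C3=C4 | C=C(C)[C@H]1CC=C(C)[C@@H](C=O)[C@]1(C)CCC(=O)OC(C)(C)C
F6 | step 7 | bridged C1-carboxyl/C3-oxygen lactone of 13 | O=C1O[C@@H]2C[C@H]1[C@@](C)(CCC(=O)OC(C)(C)C)C=C2C
F7 | step 7 | C3 hydroxy C1 Weinreb amide | CON(C)C(=O)[C@H]1C[C@@H](O)C(C)=C[C@]1(C)CCC(=O)OC(C)(C)C
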